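The numbers in the tables are simulated with constants of no real substance; noise was put on by code.

A flask that did nothing but turn starting material into target could not hold 49.4% target at 5.00 d with 0% starting material beside it, yet the autumn run does.

| flask | starting material | gas phase | protic impurity | remark | time |
|---|---|---|---|---|---|
| autumn | 0.11 M | 28 mM (held) | 0.22 M | run made earlier |  |
| dawn | 0.17 M | 28 mM (held) | 0.22 M | run made earlier |  |
| flask | 0.22 M | 28 mM (held) | 0.220 M |  | 5.0 d |

- autumn (time / d: target / %, starting material / %): 1.04: 93.3, 0; 2.08: 79.1, 0.5; 3.00: 68.6, 0.3; 4.00: 58.1, 0.4; 5.00: 49.4, 0
- dawn (time / d: target / %, starting material / %): 1.04: 94.1, 1.6; 2.08: 81.4, 0.2; 3.00: 70.7, 0.2; 4.00: 60.7, 0.9; 5.00: 52.8, 0.1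

(scatter of a reading: 0.5 percentage points)

- at the start none of the gas phase is in solution

- teal: doubling the saturation concentration of gas phase, all else as stated
- ochre: doubling the transfer coefficient of the gas phase, all else as stated

1. how much target there is at 5.0 d, in percent of the starting material charged
2. the change that raises the amount of target at 5.0 d, in percent of the starting material charged most ("none" if none brings more than 2 percentage points) (teal / ochre / none)
3. amount of target at 5.0 d, in percent of the starting material charged, after teal

So I build the flask up in layers. With the main step alone, starting material plus gas to target, the end state is 100% target.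

The second layer is a loss of target. From the second reading on, with starting material at 0.5% and 0.2%, the autumn run loses 0.161 d⁻¹ of its target and the dawn run 0.148 d⁻¹, although their charges differ. I call the mean of these readings, the fraction of target lost per day, a pseudo-first-order constant, the fade rate: 0.155 d⁻¹. Acting over the whole time, it leaves 46.1%.

The third layer is the lag: at the start none of the gas phase is in solution. Fading from 100% to the last reading needs a late start: 0.442 d in the autumn run and 0.872 d in the dawn run, longer with the larger charge. Scaling the dawn lag by charge gives 1.13 d for the flask, so I expect 54.9%.

Both runs share gas and impurity, so the readings cannot name the partner in the loss. I choose dissolved gas, and that is my judgement. Teal then sets the fade rate to 0.309 d⁻¹ and the lag to 0.565 d, giving 25.3%. Ochre keeps the fade rate with that shorter lag, giving 50.3%. Both stand lower than 54.9%, so I choose none.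

The forecast gives 55% (53.5% to 56.5%), none, and 53.3% after teal (51.5% to 55%), holding that faster gas “only makes the target earlier, exposing it to decay for longer”. We part on teal.

The flask gives 54.1%, the best change is none, and teal gives 24.3%.

    dissolved gas ⇌ dormant form (K = 40.0, k = 3.77 × 10⁻⁴ min⁻¹)
    gas phase ⇌ dissolved gas, rate k2*(csat - [dissolved gas]) (kL = 0.00688 min⁻¹)
    starting material + dissolved gas → target (k = 0.325 M⁻¹ min⁻¹)
    dissolved gas + target → over-reaction product (k = 0.00466 M⁻¹ min⁻¹)
    dissolved gas + protic impurity → quenched reagent (k = 0.00252 M⁻¹ min⁻¹)

The rest of the flask's charge stands at 5.00 d as over-reaction product, 45.9%. For the neighbour charged with 0.055 M of starting material, the dawn lag scaled by charge is 0.282 d, and the fade rate then reckons 48.2%; that flask holds 46.8%.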